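Start with the rate.

all flasks: left-handed substrate 0.17 M; right-handed substrate 0.17 M; free catalyst 1 mol%
- violet: coupling partner 6 equiv; temperature 100 °C; run made earlier
- Tuesday's: coupling partner 3.00 equiv; temperature 100 °C; time 50 min
- Wednesday's: coupling partner 3.00 equiv; temperature 75 °C; time 50 min
- Saturday's: coupling partner 3.00 equiv; temperature 125 °C; time 50 min

violet run (percent of the left-handed substrate and right-handed substrate together charged)

| time / min | left-handed product / % | left-handed substrate / % |
|---|---|---|
| 0.417 | 0.6 | 49.6 |
| 0.833 | 1.5 | 48.1 |
| 1.33 | 2.8 | 47.7 |
| 2.50 | 4.3 | 46.3 |
| 5.00 | 8.2 | 42.8 |

(readings scatter by 0.3 percentage points)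

- free catalyst is single-handed; left-handed substrate and right-handed substrate are mirror images of each other, charged as a racemate, each of them at the stated concentration
- on the list of suspects stand: coupling partner -> decomposed reagent; left-handed product <-> right-handed product; coupling partner + free catalyst + right-handed substrate -> free catalyst + right-handed product; left-handed substrate <-> right-handed substrate; coupling partner + free catalyst + left-handed substrate -> free catalyst + left-handed product; free catalyst -> spent catalyst
- the earlier runs do not show what temperature does; that part of a forecast is a guess

- the flask with the highest amount of left-handed product, in percent of the left-handed substrate and right-handed substrate together charged ("all alike" if they lie within 1.5 percentage points) (Tuesday's / Wednesday's / Saturday's / all alike)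
- final left-handed product, as a percentage of the left-handed substrate and right-handed substrate together charged, in Tuesday's
- final left-handed product, as a percentage of the left-handed substrate and right-handed substrate together charged, in Wednesday's
- final left-handed product, as a percentage of the left-handed substrate and right-handed substrate together charged, in Saturday's

The violet run makes 8.2% of left-handed product in 5.00 min. I take the rate as proportional to c(left-handed substrate) times c(coupling partner). That is an assumption. The violet run shows one amount of coupling partner. Tuesday's 3.00 equiv against violet's 6 equiv then starts at half of violet's rate. Over 50 min that rate gives 41.0%. I call this the straight-line yield, the left-handed product made if the start rate held.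

Now the slowing. The zero of my scale is the symmetric charge: without exchange, left-handed substrate plus left-handed product stays at 0.5 of the substrate charged. Violet's last reading sums to 51.0%, which is 1 percentage point over, against a scatter of 0.3 points per reading. That hints at a small refill from right-handed substrate, which I leave out.

Draining left-handed substrate lowers the straight line to 28.0%, a factor of 0.683. Each left-handed product also takes one coupling partner, so that yield uses 18.7% of Tuesday's coupling partner. Its mean rate factor is therefore 0.907. Together they give 25.4% for Tuesday's. Decomposition of coupling partner is a suspect the readings can't size, and for Wednesday's and Saturday's I commit to nothing.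

The forecast says Saturday's comes highest, with 31% for Tuesday's, 10% for Wednesday's and 42% for Saturday's; in its words, “Temperature is a guess”. My Tuesday figure is lower than its 31%.

Tuesday's ends at 25.1%, Wednesday's at 14.9% and Saturday's at 15.3%, so Tuesday's comes highest. In Saturday's flask coupling partner, the first to run out, stands at 0.867% of its charge at 50.0 min, and left-handed product already stood at 15.4% at 25.0 min. Tuesday's flask kept 0.612 of its straight-line yield, which is its mean rate as a share of the assumed start rate.

    coupling partner → decomposed reagent (k = 0.00960 /min, Ea = 104 kJ/mol)
    left-handed product ⇌ right-handed product (k = 0.00120 /min, Ea = 126 kJ/mol)
    coupling partner + free catalyst + right-handed substrate → free catalyst + right-handed product (k = 7.20 /M²/min, Ea = 63.0 kJ/mol)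
    left-handed substrate ⇌ right-handed substrate (k = 0.0900 /min, Ea = 96.0 kJ/mol)
    coupling partner + free catalyst + left-handed substrate → free catalyst + left-handed product (k = 22.0 /M²/min, Ea = 40.0 kJ/mol)
    free catalyst → spent catalyst (k = 1.40 × 10⁻⁴ /min, Ea = 116 kJ/mol)
    (constants at 100 °C)

Take Tuesday's flask with 1.80 equiv of coupling partner. Its straight-line yield is 24.6%, and Tuesday's share of it gives 15.1%. The computed flask gives 16.3%.

Readings and results were generated by integration for an exercise.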